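Take a pencil.

| flask | solid substrate | coupling partner | time |
|---|---|---|---|
| midnight | 2.5 mM | 14.7 mM | 1.0 h |
| winter | 8.0 mM | 14.7 mM | 1.0 h |
| spring | 20 mM | 14.7 mM | 1.0 h |
| dusk | 60 mM | 14.7 mM | 1.0 h |
| dawn | 200 mM | 14.7 mM | 1.0 h |

    solid substrate ⇌ dissolved substrate, rate k1*(cs1 - [dissolved substrate]) while solid is left; crystals form when [dissolved substrate] > cs1 (cs1 = 9.3 mM, k1 = 0.47 /min)
    dissolved substrate + coupling partner → target (k2 = 5.4 /M/min)
    dissolved substrate + target → side product (k3 = 2.0 /M/min)
    solid product ⇌ target, rate k4*(cs4 - [target]) while solid is left; crystals form when [target] > cs4 (cs4 = 2.6 mM, k4 = 8.6 /min)
    2 coupling partner → self-condensation product (k5 = 7.6 /M/min)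

- percentages count the solid substrate that a species holds: one side product counts as two
- target is meant together with its solid product
- for a step with 2 of a species take k times the square, and two of it per event
- solid, in amounts per volume of the solution: solid substrate, solid product
- at the start none of the solid substrate is in solution
- the concentration of target that is asked is that of its free form alone
- "hardly changes" means that all values lie within two and a half points (for a concentration: within two and a half percent of the largest)
- run time (midnight): 1.0 h

- [target] (only what is free in solution) at the end for midnight, winter, spring, dusk, dawn, in this order
- how that number moves from the first to the last of them (rises all the way / hardly changes / falls all the way / rises, then falls / falls, then rises)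

Turn the question round: what must hold for the row to rise to its last flask? Once [dissolved substrate] stands at its solubility, more solid does not raise it, yet that same dissolved substrate eats the target with a steady pseudo-first-order rate constant. So for a rising row I ask for a target that outlasts the run. Reckon the target's life at the ceiling:

life = 1 / (2.0 /M/min × 9.3 mM) = 53.8 min

This target's life at the ceiling is shorter than the run of 1.0 h, and 1.12 lives fit into the hour, so a flask held at that ceiling stands on the wrong side. How much target is born, then, to be eaten?

With [dissolved substrate] at the ceiling, the coupling partner feeds two steps, which take equal shares at the level

balance = 5.4 /M/min × 9.3 mM / (2 × 7.6 /M/min) = 3.30 mM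

Following the partner down, the target born is the balance times ln(1 + partner/balance). My first round, from the charge of 14.7 mM, gives 5.60 mM.

Now go round once more. The substrate needs about 2.13 min to arrive, and I let self-condensation work alone for that time, which brings the partner to 9.96 mM. Starting from there, the target born is

4.59 mM

Half of that is born by the time the partner reaches the balance, at about 10.2 min. Taking that moment as the birth of the whole batch, what survives to the end is

4.59 mM × exp(−(60 min − 10.2 min) / 53.8 min) = 1.82 mM

I therefore commit to a flat row near 1.82 mM from spring on, where the charge of 20 mM exceeds the solubility. Winter, at 8.0 mM, lies under the solubility, so I expect a longer-lived target and a peak there, above a low midnight.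

The forecast gave 1.3 mM, 2.55 mM, 2.05 mM, 2.05 mM and 2.05 mM, shape rises, then falls, holding that “undissolved solid pins the dissolved substrate near” 9.3 mM.

The simulation gives 1.25 mM, 2.42 mM, 2.05 mM, 2.05 mM and 2.05 mM, shape rises, then falls, so my flat part lies 0.230 mM low.

In spring [dissolved substrate] reads 9.20 mM at the end, which keeps the target's life near 53.8 min, shorter than the 1.0 h run, and free target stands at 2.05 mM. In midnight [dissolved substrate] reads 0.951 mM at the end, which stretches the same life to 8.76 h, longer than the run, and at that moment the target is made faster than it is used up, by a factor of 1.79.

The rate constants are assumed.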